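**Assumption:** the target SMILES has no stereocentre and no stereogenic double bond, so the compound is achiral and no stereocontrol is needed; all enol/keto forms are drawn in the tautomer of the given SMILES.

## Retrosynthetic overview

1. Target 19 is cut at both CH2 bridges (Mannich base to quinone methide couplings): ring A unit 7 plus the B–C dimer 16; 16 is cut into ring C phenol 13 and ring B phenol 5.
2. Ring B is formed first: 5 by C6→C1 Claisen closure of tetraketide ester 4, released from pyrone 3 (pyrone 1 plus butyryl unit 2).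
3. Ring A needs no new ring closure: 7 comes from 5 by dearomatising gem-C-dimethylation.
4. Ring C is formed second (key step): methoxide opens the 2-methoxy-γ-pyrone 11 and a vinylogous Claisen re-closure gives 13 with OMe and C-Me already in place; 11 comes from 1 via 9 and 10.
5. Order: ring B → ring A (from B) → ring C → C–B bridge → A–B bridge.

## Route

Step 1
Reactants: 1 triacetic acid lactone (4-hydroxy-6-methyl-2H-pyran-2-one); 2 N-methoxy-N-methylbutanamide
Product: 3 4-hydroxy-6-(2-oxopentyl)-2H-pyran-2-one
Conditions: LDA (2.2 equiv), THF, −78 °C; then 2 (1.0 equiv), −78 → 0 °C; 1 M HCl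
Reagents that add atoms: none
Why: The lithium pyronate is deprotonated at the 6-methyl group to the C,O-dianion, which is acylated only at the terminal carbanion (lateral Claisen-type acylation of a dianion), and the Weinreb chelate holds the adduct at the ketone oxidation level.

Step 2
Reactants: 3 4-hydroxy-6-(2-oxopentyl)-2H-pyran-2-one
Product: 5 phlorobutyrophenone [1-(2,4,6-trihydroxyphenyl)butan-1-one], via methyl 3,5,7-trioxodecanoate 4 (not isolated)
Conditions: Mg(OMe)2 (4 equiv), MeOH, reflux; then 1 M HCl
Reagents that add atoms: none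
Why: Methoxide opens the lactone to the Mg chelate of triketo ester 4, whose C6 carbanion attacks the ester carbonyl and expels methoxide again (intramolecular Claisen condensation, the C6→C1 closure of the phloroglucinol-forming polyketide synthase), Mg2+ chelation suppressing the C2→C7 aldol mode, and enolisation gives the arene.

Step 3
Reactants: 5 phlorobutyrophenone
Product: 7 butyrylfilicinic acid (2-butanoyl-3,5-dihydroxy-6,6-dimethylcyclohexa-2,4-dien-1-one), via 3-methylphlorobutyrophenone 6 (not isolated)
Conditions: NaOMe (3 equiv), MeI (2.2 equiv), MeOH, 0 °C → rt; 1 M HCl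
Reagents that add atoms: iodomethane, CI
Why: In methanol the phloroglucinolate is alkylated on carbon and the second methyl group enters the already methylated carbon to give the non-aromatic gem-dimethyl β-triketone (dearomatising C-alkylation of a phloroglucinol), 7 being separated from mono- and trimethylated by-products by chromatography.

Step 4
Reactants: 1 triacetic acid lactone
Product: 9 4-hydroxy-3,6-dimethyl-2H-pyran-2-one, via methylidene pyrandione 8 (not isolated)
Conditions: (CH2O)n (1.2 equiv), Hantzsch ester (1.1 equiv), L-proline (20 mol %), EtOH, rt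
Reagents that add atoms: formaldehyde (as paraformaldehyde), C=O
Why: Knoevenagel condensation at C3 gives the methylidene dione 8, which is reduced at once by conjugate hydride transfer from the Hantzsch ester (three-component reductive alkylation), and any 3,3'-methylene-bis adduct re-enters through retro-Michael cleavage under the amine catalyst.

Step 5
Reactants: 9 4-hydroxy-3,6-dimethyl-2H-pyran-2-one
Product: 10 2-methoxy-3,6-dimethyl-4H-pyran-4-one
Conditions: MeOTf (1.2 equiv), CH2Cl2, rt; aq. NaHCO3
Reagents that add atoms: methyl trifluoromethanesulfonate, COS(=O)(=O)C(F)(F)F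
Why: Without base the hard electrophile alkylates the lactone carbonyl oxygen of the neutral hydroxypyrone and loss of the 4-OH proton leaves the 2-methoxy-4-pyranone (kinetic O-alkylation, the usual entry to 2-methoxy-γ-pyrones).

Step 6
Reactants: 10 2-methoxy-3,6-dimethyl-4H-pyran-4-one; 2 N-methoxy-N-methylbutanamide
Product: 11 2-methoxy-3-methyl-6-(2-oxopentyl)-4H-pyran-4-one
Conditions: LiHMDS (2.1 equiv), THF, −78 °C; then 2 (1.1 equiv), −78 → −20 °C; aq. NH4Cl
Reagents that add atoms: none
Why: The 6-methyl group is the only vinylogously acidic position of 10 (the 3-methyl is cross-conjugated), so the lateral dienolate forms and is C-acylated by the Weinreb amide (lateral Claisen-type acylation), the second equivalent of base covering the acidic product.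

Step 7
Reactants: 11 2-methoxy-3-methyl-6-(2-oxopentyl)-4H-pyran-4-one
Product: 13 1-(4,6-dihydroxy-2-methoxy-3-methylphenyl)butan-1-one, via open-chain ketene acetal 12 (not isolated)
Conditions: Mg(OMe)2 (3 equiv), MeOH, reflux; then 1 M HCl
Reagents that add atoms: none
Why: Proposed new method: methoxide adds to C2 of 11 (the vinylogous-carbonate carbon, where oxygen nucleophiles attack 2-alkoxy-4-pyranones) and opens the ring to the Mg-chelated ketene acetal 12, whose C6 carbanion between the C5 and C7 carbonyls closes on C1 by addition–elimination, expelling one methoxide and keeping the other (a vinylogous Claisen, again the C6→C1 polyketide closure), so the OMe ends ortho to the acyl group and next to the C-methyl; aromatisation drains the reversible pyranone/open-chain equilibrium and the aldol mode is blocked because C2 of 12 carries no hydrogen; closest known reactions are the Mg(OMe)2 conversion of 6-(2-oxoalkyl)-4-hydroxy-2-pyrones into acylphloroglucinols and base-induced ring opening/recyclisation of 4-pyranones.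

Step 8
Reactants: 13 1-(4,6-dihydroxy-2-methoxy-3-methylphenyl)butan-1-one; 5 phlorobutyrophenone
Product: 16 1-[3-[(3-butanoyl-2,4,6-trihydroxyphenyl)methyl]-2,4-dihydroxy-6-methoxy-5-methylphenyl]butan-1-one, via Mannich base 14 (not isolated), via o-quinone methide 15 (not isolated)
Conditions: CH2(NMe2)2 (1.0 equiv), dioxane, 50 °C; then 5 (3 equiv), AcOH (2 equiv), 90 °C
Reagents that add atoms: bis(dimethylamino)methane, CN(C)CN(C)C
Why: The only free ring carbon of 13 is aminomethylated (phenolic Mannich reaction), 14 loses dimethylamine on heating to the o-quinone methide 15, and 5 adds through one of its two equivalent ring carbons (Michael-type Friedel–Crafts alkylation), its excess holding back double alkylation.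

Step 9
Reactants: 7 butyrylfilicinic acid; 16 the B–C dimer from step 8
Product: 19 Filixsaure (target), via Mannich base 17 (not isolated), via methylidene trione 18 (not isolated)
Conditions: CH2(NMe2)2 (1.0 equiv), MeCN, 0 °C → rt; then 16 (1.0 equiv), AcOH (2 equiv), 45 °C
Reagents that add atoms: bis(dimethylamino)methane, CN(C)CN(C)C
Why: Complete aminomethylation of the enolic CH of 7 leaves no free 7 to give the symmetrical dimer, the zwitterionic Mannich base 17 eliminates dimethylamine under mild warming to the methylidene trione 18, and the single remaining ring carbon of 16 (ring B) adds to it (retro-Mannich/Michael sequence), with the acetic acid buffer suppressing base-induced bridge exchange and no stereocentre being formed.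

## Compound list

1 | triacetic acid lactone (4-hydroxy-6-methyl-2H-pyran-2-one) | CC1=CC(O)=CC(=O)O1 | starting material
2 | N-methoxy-N-methylbutanamide | CCCC(=O)N(C)OC | starting material
3 | 4-hydroxy-6-(2-oxopentyl)-2H-pyran-2-one | CCCC(=O)CC1=CC(O)=CC(=O)O1 | intermediate
4 | methyl 3,5,7-trioxodecanoate | CCCC(=O)CC(=O)CC(=O)CC(=O)OC | intermediate (not isolated)
5 | phlorobutyrophenone, 1-(2,4,6-trihydroxyphenyl)butan-1-one | CCCC(=O)c1c(O)cc(O)cc1O | intermediate
6 | 3-methylphlorobutyrophenone, 1-(2,4,6-trihydroxy-3-methylphenyl)butan-1-one | CCCC(=O)c1c(O)cc(O)c(C)c1O | intermediate (not isolated)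
7 | butyrylfilicinic acid, 2-butanoyl-3,5-dihydroxy-6,6-dimethylcyclohexa-2,4-dien-1-one | CCCC(=O)C1=C(O)C=C(O)C(C)(C)C1=O | intermediate
8 | 6-methyl-3-methylidene-2H-pyran-2,4(3H)-dione | C=C1C(=O)C=C(C)OC1=O | intermediate (not isolated)
9 | 4-hydroxy-3,6-dimethyl-2H-pyran-2-one | CC1=CC(O)=C(C)C(=O)O1 | intermediate
10 | 2-methoxy-3,6-dimethyl-4H-pyran-4-one | COC1=C(C)C(=O)C=C(C)O1 | intermediate
11 | 2-methoxy-3-methyl-6-(2-oxopentyl)-4H-pyran-4-one | COC1=C(C)C(=O)C=C(CC(=O)CCC)O1 | intermediate
12 | 1,1-dimethoxy-2-methyldec-1-ene-3,5,7-trione (open-chain ketene acetal) | COC(OC)=C(C)C(=O)CC(=O)CC(=O)CCC | intermediate (not isolated)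
13 | 1-(4,6-dihydroxy-2-methoxy-3-methylphenyl)butan-1-one | CCCC(=O)c1c(O)cc(O)c(C)c1OC | intermediate
14 | 1-[3-[(dimethylamino)methyl]-2,4-dihydroxy-6-methoxy-5-methylphenyl]butan-1-one | CCCC(=O)c1c(O)c(CN(C)C)c(O)c(C)c1OC | intermediate (not isolated)
15 | 2-butanoyl-5-hydroxy-3-methoxy-4-methyl-6-methylidenecyclohexa-2,4-dien-1-one (o-quinone methide) | C=C1C(O)=C(C)C(OC)=C(C(=O)CCC)C1=O | intermediate (not isolated)
16 | 1-[3-[(3-butanoyl-2,4,6-trihydroxyphenyl)methyl]-2,4-dihydroxy-6-methoxy-5-methylphenyl]butan-1-one | CCCC(=O)c1c(O)cc(O)c(Cc2c(O)c(C)c(OC)c(C(=O)CCC)c2O)c1O | intermediate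
17 | 2-butanoyl-4-[(dimethylamino)methyl]-3,5-dihydroxy-6,6-dimethylcyclohexa-2,4-dien-1-one | CCCC(=O)C1=C(O)C(CN(C)C)=C(O)C(C)(C)C1=O | intermediate (not isolated)
18 | 2-butanoyl-3-hydroxy-6,6-dimethyl-4-methylidenecyclohex-2-ene-1,5-dione | CCCC(=O)C1=C(O)C(=C)C(=O)C(C)(C)C1=O | intermediate (not isolated)
19 | Filixsaure, 2-butanoyl-4-[[3-butanoyl-5-[(3-butanoyl-2,6-dihydroxy-4-methoxy-5-methylphenyl)methyl]-2,4,6-trihydroxyphenyl]methyl]-3,5-dihydroxy-6,6-dimethylcyclohexa-2,4-dien-1-one | CCCC(=O)C1=C(O)C(Cc2c(O)c(Cc3c(O)c(C)c(OC)c(C(=O)CCC)c3O)c(O)c(C(=O)CCC)c2O)=C(O)C(C)(C)C1=O | target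

## Step count and risks

Total step count: 9. Longest linear sequence: 6 steps (1 → 9 → 10 → 11 → 13 → 16 → 19; steps 4 to 9).

**Step 7 (most likely to fail).** The ring construction is new. Methoxide could attack C6 instead of C2, which would give the regioisomer with the methyl between two hydroxyls. The open chain could simply re-close to the pyranone, or the pyranone could be demethylated to the α-pyrone. The fallback places the O-methyl after ring formation instead of during it; it sets out from 9 and comes back at 13. The dianion of 9 (LDA, THF, −78 °C) is acylated with 2 to 4-hydroxy-3-methyl-6-(2-oxopentyl)-2H-pyran-2-one F1. Mg(OMe)2 in refluxing methanol opens F1 to methyl 2-methyl-3,5,7-trioxodecanoate F2, which closes by Claisen condensation to 3-methylphlorobutyrophenone 6, now isolated. MOMCl/i-Pr2NEt protects the para hydroxyl and the less hindered ortho hydroxyl, leaving the chelated hydroxyl next to the methyl free, to give 1-[2-hydroxy-4,6-bis(methoxymethoxy)-3-methylphenyl]butan-1-one F3. MeI/K2CO3 in DMF gives 1-[2-methoxy-4,6-bis(methoxymethoxy)-3-methylphenyl]butan-1-one F4, and HCl in methanol removes both acetals to give 13.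

**Step 9.** The final union can suffer retro-Michael exchange of the bridges, giving albaspidin-type and symmetrical trimers, and the ring B carbon of 16 is hindered. The fallback reverses the roles of the partners; it sets out from 16 and comes back at 19. 16 is aminomethylated with CH2(NMe2)2 at its free ring B carbon and the product is isolated: 1-[3-[[3-butanoyl-5-[(dimethylamino)methyl]-2,4,6-trihydroxyphenyl]methyl]-2,4-dihydroxy-6-methoxy-5-methylphenyl]butan-1-one F5. Heating F5 with 7 (3 equiv) in dioxane/AcOH at 80 °C generates the ring B quinone methide 4-butanoyl-2-[(3-butanoyl-2,6-dihydroxy-4-methoxy-5-methylphenyl)methyl]-3,5-dihydroxy-6-methylidenecyclohexa-2,4-dien-1-one F6, which is captured by the enolic carbon of 7 to give 19. Here 7 is the better nucleophile, can be used in excess and recovered, and never carries the electrophilic carbon, so the symmetrical dimer of 7 cannot form.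

**Step 4.** Formaldehyde may drain 1 into the 3,3'-methylene-bis(pyrone) faster than the Hantzsch ester reduces 8. The fallback traps the methylidene dione with sulfur and reduces in a separate operation; it sets out from 1 and comes back at 9. 1, paraformaldehyde and thiophenol (piperidine/AcOH cat., EtOH, reflux) give, via 8, the stable sulfide 4-hydroxy-6-methyl-3-[(phenylsulfanyl)methyl]-2H-pyran-2-one F7. Raney nickel in refluxing ethanol desulfurises F7 to 9.

## Further compounds

F1 | step 7 | 4-hydroxy-3-methyl-6-(2-oxopentyl)-2H-pyran-2-one | CCCC(=O)CC1=CC(O)=C(C)C(=O)O1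
F2 | step 7 | methyl 2-methyl-3,5,7-trioxodecanoate | CCCC(=O)CC(=O)CC(=O)C(C)C(=O)OC
F3 | step 7 | 1-[2-hydroxy-4,6-bis(methoxymethoxy)-3-methylphenyl]butan-1-one | CCCC(=O)c1c(O)c(C)c(OCOC)cc1OCOC
F4 | step 7 | 1-[2-methoxy-4,6-bis(methoxymethoxy)-3-methylphenyl]butan-1-one | CCCC(=O)c1c(OC)c(C)c(OCOC)cc1OCOC
F5 | step 9 | 1-[3-[[3-butanoyl-5-[(dimethylamino)methyl]-2,4,6-trihydroxyphenyl]methyl]-2,4-dihydroxy-6-methoxy-5-methylphenyl]butan-1-one | CCCC(=O)c1c(O)c(CN(C)C)c(O)c(Cc2c(O)c(C)c(OC)c(C(=O)CCC)c2O)c1O
F6 | step 9 | 4-butanoyl-2-[(3-butanoyl-2,6-dihydroxy-4-methoxy-5-methylphenyl)methyl]-3,5-dihydroxy-6-methylidenecyclohexa-2,4-dien-1-one | C=C1C(=O)C(Cc2c(O)c(C)c(OC)c(C(=O)CCC)c2O)=C(O)C(C(=O)CCC)=C1O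
F7 | step 4 | 4-hydroxy-6-methyl-3-[(phenylsulfanyl)methyl]-2H-pyran-2-one | CC1=CC(O)=C(CSc2ccccc2)C(=O)O1
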